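The route reads the enol-ether double bond C10=C11, shared by the oxepine and dihydropyran rings, as a masked α-aryl ketone: C10 (on ring B, bearing the pyran oxygen) is an acyl carbon, C11 (on ring A, bearing the pyran CH2) a benzylic carbon. Everything rests on forming the C10–C11 bond by intramolecular acylation of a sulfone-stabilised benzylic carbanion with the activated ring-B carboxyl group. That single operation closes the seven-membered ring of an open diaryl ether that already carries the complete (S,S)-diol side chain, set by Sharpless epoxidation of nerol and Payne rearrangement–opening. Desulfonylation and cyclodehydration through the tertiary alcohol then deliver the pyran.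

Key step: step 11

Remark: dibenzo[b,f]oxepine numbering is used (C10 and C11 are the two olefinic carbons; ring A carries the prenyl group, ring B the other phenol). 5-Bromo-2-fluoro-4-hydroxybenzaldehyde is assumed to be a catalogue compound.

Step 1
Reactants: 1 nerol, (2Z)-3,7-dimethylocta-2,6-dien-1-ol
Product: 2 (2R,3S)-2,3-epoxynerol = [(2R,3S)-3-methyl-3-(4-methylpent-3-en-1-yl)oxiran-2-yl]methanol
Conditions: Ti(OiPr)4 (10 mol%), D-(−)-diethyl tartrate (12 mol%), t-BuOOH, 4 Å molecular sieves, CH2Cl2, −20 °C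
Reagents that add atoms: tert-butyl hydroperoxide, CC(C)(C)OO
Why: Sharpless asymmetric epoxidation: the allylic hydroxyl binds the catalyst formed from Ti(OiPr)4 and D-(−)-diethyl tartrate, which should deliver oxygen to one face of the 2,3-olefin only and so set C2 (R) and C3 (S) together by reagent control, while the remote isopropylidene olefin has no directing hydroxyl and stays intact.

Step 2
Reactants: 3 5-bromo-2-fluoro-4-hydroxybenzaldehyde
Product: 4 2-fluoro-4-hydroxy-5-(3-methylbut-2-en-1-yl)benzaldehyde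
Conditions: Bu3SnCH2CH=CMe2, Pd(PPh3)4 (5 mol%), DMF, 90 °C
Reagents that add atoms: tributyl(3-methylbut-2-en-1-yl)stannane, CCCC[Sn](CCCC)(CCCC)CC=C(C)C
Why: Stille coupling: oxidative addition of zerovalent palladium into the C–Br bond and transmetallation of the allylic stannane should give the linear prenyl arene, the site ortho to the hydroxyl being fixed by the bromine of the purchased aldehyde.

Step 3
Reactants: 4 2-fluoro-4-hydroxy-5-(3-methylbut-2-en-1-yl)benzaldehyde
Product: 5 2-fluoro-5-(3-methylbut-2-en-1-yl)-4-(prop-2-en-1-yloxy)benzaldehyde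
Conditions: allyl bromide, K2CO3, DMF, rt
Reagents that add atoms: allyl bromide, C=CCBr
Why: Williamson ether synthesis on the acidic para-formyl phenol; the allyl ether keeps this oxygen from becoming a phenoxide that would switch off the fluorine for step 5, and it can later be removed without acid.

Step 4
Reactants: 6 methyl 2,4-dihydroxybenzoate
Product: 7 methyl 2-hydroxy-4-(prop-2-en-1-yloxy)benzoate
Conditions: allyl bromide (1.05 equiv), K2CO3, acetone, reflux
Reagents that add atoms: allyl bromide, C=CCBr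
Why: Williamson ether synthesis that should be selective for the 4-hydroxyl, because the 2-hydroxyl is hydrogen-bonded to the ester carbonyl and far less nucleophilic.

Step 5
Reactants: 5 2-fluoro-5-(3-methylbut-2-en-1-yl)-4-(prop-2-en-1-yloxy)benzaldehyde and 7 methyl 2-hydroxy-4-(prop-2-en-1-yloxy)benzoate
Product: 8 methyl 2-[2-formyl-4-(3-methylbut-2-en-1-yl)-5-(prop-2-en-1-yloxy)phenoxy]-4-(prop-2-en-1-yloxy)benzoate
Conditions: K2CO3, DMF, 110 °C
Reagents that add atoms: none
Why: Nucleophilic aromatic substitution (addition–elimination): the fluorine ortho to the formyl group should be displaced by the phenoxide of 7 through a Meisenheimer intermediate, joining ring A to ring B as the diaryl ether.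

Step 6
Reactants: 8 the diaryl ether aldehyde
Product: 9 methyl 2-[2-(hydroxymethyl)-4-(3-methylbut-2-en-1-yl)-5-(prop-2-en-1-yloxy)phenoxy]-4-(prop-2-en-1-yloxy)benzoate
Conditions: NaBH4, MeOH–THF, 0 °C
Reagents that add atoms: none
Why: Chemoselective borohydride reduction of the aldehyde, the methyl ester and the olefins being inert to NaBH4 at 0 °C.

Step 7
Reactants: 9 the benzylic alcohol
Product: 11 methyl 2-[2-(benzenesulfonylmethyl)-4-(3-methylbut-2-en-1-yl)-5-(prop-2-en-1-yloxy)phenoxy]-4-(prop-2-en-1-yloxy)benzoate, via benzylic bromide 10 (not isolated)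
Conditions: CBr4, PPh3, CH2Cl2, 0 °C; then PhSO2Na, DMF, rt
Reagents that add atoms: sodium benzenesulfinate, [Na+].[O-]S(=O)c1ccccc1
Why: Appel bromination of the electron-rich benzylic alcohol followed by S-alkylation of the sulfinate anion (SN2) should install the sulfone that acidifies the C11–H bonds.

Step 8
Reactants: 11 the sulfone ester
Product: 12 2-[2-(benzenesulfonylmethyl)-4-(3-methylbut-2-en-1-yl)-5-(prop-2-en-1-yloxy)phenoxy]-4-(prop-2-en-1-yloxy)benzoic acid
Conditions: LiOH, THF–MeOH–H2O, 50 °C; then 1 M HCl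
Reagents that add atoms: lithium hydroxide, [Li+].[OH-]
Why: Saponification (acyl substitution by hydroxide) gives a carboxylate that is inert to carbanions, so that the sulfonyl carbanion of step 9 is alkylated instead of cyclising prematurely onto ring B.

Step 9
Reactants: 12 the sulfone acid and 2 (2R,3S)-2,3-epoxynerol
Product: 14 2-{2-[(3S,4S)-1-(benzenesulfonyl)-3,4-dihydroxy-4,8-dimethylnon-7-en-1-yl]-4-(3-methylbut-2-en-1-yl)-5-(prop-2-en-1-yloxy)phenoxy}-4-(prop-2-en-1-yloxy)benzoic acid (both epimers at the sulfonyl-bearing carbon), via Payne epoxide 13 (not isolated)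
Conditions: NaN(SiMe3)2 (3.5 equiv), THF–DMPU, −78 → 40 °C; then 1 M HCl
Reagents that add atoms: none
Why: Payne rearrangement followed by alkylation of a sulfone carbanion: the alkoxide of 2 should equilibrate with terminal epoxide 13 by intramolecular SN2 attack at C2 (inversion, which creates the (S)-carbinol centre, while the tertiary (S)-centre keeps its C–O bond), and the sulfonyl carbanion of 12 should then open 13 at its unhindered CH2 terminus, the faster reaction of the terminal epoxide draining the equilibrium.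

Step 10
Reactants: 14 the diol acid
Product: 16 2-{2-[(3S,4S)-1-(benzenesulfonyl)-3-[(tert-butyldimethylsilyl)oxy]-4-hydroxy-4,8-dimethylnon-7-en-1-yl]-4-(3-methylbut-2-en-1-yl)-5-(prop-2-en-1-yloxy)phenoxy}-4-(prop-2-en-1-yloxy)benzoic acid, via bis-silyl ester 15 (not isolated)
Conditions: TBSCl (2.5 equiv), imidazole, DMF, rt; then THF–H2O–AcOH, rt
Reagents that add atoms: tert-butyldimethylsilyl chloride, CC(C)(C)[Si](C)(C)Cl
Why: Silyl ether formation that should stop at the secondary hydroxyl because the tertiary one is too hindered for TBSCl–imidazole, the silyl ester formed at the acid being hydrolysed again on mild aqueous acid treatment; the secondary oxygen is thereby barred from the later ring closure onto C10.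

Step 11
Reactants: 16 the silyl-protected sulfone acid
Product: 18 11-(benzenesulfonyl)-11-{(2S,3S)-2-[(tert-butyldimethylsilyl)oxy]-3-hydroxy-3,7-dimethyloct-6-en-1-yl}-2-(3-methylbut-2-en-1-yl)-3,7-bis(prop-2-en-1-yloxy)dibenzo[b,f]oxepin-10(11H)-one, via acyl imidazolide 17 (not isolated)
Conditions: CDI (1.1 equiv), THF, rt; then NaN(SiMe3)2 (3.5 equiv), THF, −78 → 0 °C; aq. NH4Cl
Reagents that add atoms: none
Why: CDI turns the ring-B carboxylic acid into acyl imidazolide 17, and NaN(SiMe3)2 then removes the only acidic C–H (α to the sulfone, benzylic on ring A), so that the tertiary carbanion adds to the acyl carbon and expels imidazolide, an intramolecular Claisen-type C-acylation that forms the C10–C11 bond. The closest known reaction type is the acylation of metallated sulfones by N-acylimidazoles or esters to β-keto sulfones, here run in a Dieckmann-like ring-closing sense. The oxepine ring closes by 7-exo-trig attack on the acyl carbon; no other ring is formed, and the tertiary alkoxide can at most add reversibly to the new ketone as a six-membered hemiketal. C11 becomes a quaternary stereocentre that is not controlled and need not be, because it is flattened in step 12; the (S,S) centres of the side chain are remote from the reacting atoms and untouched. The step needs C-acylation by the carbanion and not O-acylation by the alkoxide: imidazolide is a non-nucleophilic leaving group, so the acylation should be irreversible, the tertiary alkoxide could reach the acyl carbon only through an eleven-membered ring, and the ring-B carboxyl group was kept inert until now so that it is switched on only after the chain is in place.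

Step 12
Reactants: 18 the cyclic β-keto sulfone
Product: 20 bis-allyl silyl-protected target (pyran closed: (2S,3S)-3-[(tert-butyldimethylsilyl)oxy]-2-methyl-2-(4-methylpent-3-en-1-yl)-3,4-dihydro-2H-pyran fused at C10–C11 of 2-(3-methylbut-2-en-1-yl)-3,7-bis(prop-2-en-1-yloxy)dibenzo[b,f]oxepine with the ring oxygen on C10), via desulfonylated ketone 19 (not isolated)
Conditions: SmI2 (2.5 equiv), THF–MeOH, −78 °C; then PPTS (cat.), 4 Å molecular sieves, toluene, 60 °C
Reagents that add atoms: none
Why: Reductive desulfonylation of the α-sulfonyl ketone by electron transfer from SmI2 should give the C11–H ketone, and acid-catalysed hemiketalisation–dehydration by the only free hydroxyl, the tertiary one, should then form the six-membered enol ether with both C–O bonds at the stereocentres left intact (retention).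

Step 13
Reactants: 20 the protected target
Product: 22 CNP0185870.1 (the target), via bisphenol silyl ether 21 (not isolated)
Conditions: Pd(PPh3)4 (5 mol%), morpholine, THF, rt; then Bu4NF, THF, rt; aq. NH4Cl
Reagents that add atoms: none
Why: Tsuji–Trost deallylation (ionisation of the aryl allyl ethers by Pd(PPh3)4, morpholine as allyl acceptor) should free both phenols under neutral conditions and fluoride-driven Si–O cleavage should then free the secondary alcohol, no acid touching the enol ether or the prenyl groups.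

Compound list

1 | nerol, (2Z)-3,7-dimethylocta-2,6-dien-1-ol | CC(C)=CCC/C(C)=C\CO | starting material
2 | (2R,3S)-2,3-epoxynerol, [(2R,3S)-3-methyl-3-(4-methylpent-3-en-1-yl)oxiran-2-yl]methanol | OC[C@H]1O[C@@]1(C)CCC=C(C)C | intermediate
3 | 5-bromo-2-fluoro-4-hydroxybenzaldehyde | O=Cc1cc(Br)c(O)cc1F | starting material
4 | 2-fluoro-4-hydroxy-5-(3-methylbut-2-en-1-yl)benzaldehyde | O=Cc1cc(CC=C(C)C)c(O)cc1F | intermediate
5 | 2-fluoro-5-(3-methylbut-2-en-1-yl)-4-(prop-2-en-1-yloxy)benzaldehyde | O=Cc1cc(CC=C(C)C)c(OCC=C)cc1F | intermediate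
6 | methyl 2,4-dihydroxybenzoate | COC(=O)c1ccc(O)cc1O | starting material
7 | methyl 2-hydroxy-4-(prop-2-en-1-yloxy)benzoate | COC(=O)c1ccc(OCC=C)cc1O | intermediate
8 | methyl 2-[2-formyl-4-(3-methylbut-2-en-1-yl)-5-(prop-2-en-1-yloxy)phenoxy]-4-(prop-2-en-1-yloxy)benzoate | COC(=O)c1ccc(OCC=C)cc1Oc1cc(OCC=C)c(CC=C(C)C)cc1C=O | intermediate
9 | methyl 2-[2-(hydroxymethyl)-4-(3-methylbut-2-en-1-yl)-5-(prop-2-en-1-yloxy)phenoxy]-4-(prop-2-en-1-yloxy)benzoate | COC(=O)c1ccc(OCC=C)cc1Oc1cc(OCC=C)c(CC=C(C)C)cc1CO | intermediate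
10 | methyl 2-[2-(bromomethyl)-4-(3-methylbut-2-en-1-yl)-5-(prop-2-en-1-yloxy)phenoxy]-4-(prop-2-en-1-yloxy)benzoate (not isolated) | COC(=O)c1ccc(OCC=C)cc1Oc1cc(OCC=C)c(CC=C(C)C)cc1CBr | intermediate
11 | methyl 2-[2-(benzenesulfonylmethyl)-4-(3-methylbut-2-en-1-yl)-5-(prop-2-en-1-yloxy)phenoxy]-4-(prop-2-en-1-yloxy)benzoate | COC(=O)c1ccc(OCC=C)cc1Oc1cc(OCC=C)c(CC=C(C)C)cc1CS(=O)(=O)c1ccccc1 | intermediate
12 | 2-[2-(benzenesulfonylmethyl)-4-(3-methylbut-2-en-1-yl)-5-(prop-2-en-1-yloxy)phenoxy]-4-(prop-2-en-1-yloxy)benzoic acid | OC(=O)c1ccc(OCC=C)cc1Oc1cc(OCC=C)c(CC=C(C)C)cc1CS(=O)(=O)c1ccccc1 | intermediate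
13 | (2S)-6-methyl-2-[(2S)-oxiran-2-yl]hept-5-en-2-ol, the Payne-rearranged terminal epoxide of 2, present as its sodium alkoxide (not isolated) | C1O[C@@H]1[C@@](C)(O)CCC=C(C)C | intermediate
14 | 2-{2-[(3S,4S)-1-(benzenesulfonyl)-3,4-dihydroxy-4,8-dimethylnon-7-en-1-yl]-4-(3-methylbut-2-en-1-yl)-5-(prop-2-en-1-yloxy)phenoxy}-4-(prop-2-en-1-yloxy)benzoic acid, both epimers at the sulfonyl-bearing carbon | OC(=O)c1ccc(OCC=C)cc1Oc1cc(OCC=C)c(CC=C(C)C)cc1C(S(=O)(=O)c1ccccc1)C[C@H](O)[C@@](C)(O)CCC=C(C)C | intermediate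
15 | tert-butyldimethylsilyl ester of 16 (silyl ester and secondary silyl ether; not isolated) | CC(C)(C)[Si](C)(C)OC(=O)c1ccc(OCC=C)cc1Oc1cc(OCC=C)c(CC=C(C)C)cc1C(S(=O)(=O)c1ccccc1)C[C@H](O[Si](C)(C)C(C)(C)C)[C@@](C)(O)CCC=C(C)C | intermediate
16 | 2-{2-[(3S,4S)-1-(benzenesulfonyl)-3-[(tert-butyldimethylsilyl)oxy]-4-hydroxy-4,8-dimethylnon-7-en-1-yl]-4-(3-methylbut-2-en-1-yl)-5-(prop-2-en-1-yloxy)phenoxy}-4-(prop-2-en-1-yloxy)benzoic acid | OC(=O)c1ccc(OCC=C)cc1Oc1cc(OCC=C)c(CC=C(C)C)cc1C(S(=O)(=O)c1ccccc1)C[C@H](O[Si](C)(C)C(C)(C)C)[C@@](C)(O)CCC=C(C)C | intermediate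
17 | 1H-imidazol-1-yl ketone (acyl imidazolide) of 16 (not isolated) | O=C(c1ccc(OCC=C)cc1Oc1cc(OCC=C)c(CC=C(C)C)cc1C(S(=O)(=O)c1ccccc1)C[C@H](O[Si](C)(C)C(C)(C)C)[C@@](C)(O)CCC=C(C)C)n1ccnc1 | intermediate
18 | 11-(benzenesulfonyl)-11-{(2S,3S)-2-[(tert-butyldimethylsilyl)oxy]-3-hydroxy-3,7-dimethyloct-6-en-1-yl}-2-(3-methylbut-2-en-1-yl)-3,7-bis(prop-2-en-1-yloxy)dibenzo[b,f]oxepin-10(11H)-one, both epimers at C11 | O=C1c2ccc(OCC=C)cc2Oc2cc(OCC=C)c(CC=C(C)C)cc2C1(S(=O)(=O)c1ccccc1)C[C@H](O[Si](C)(C)C(C)(C)C)[C@@](C)(O)CCC=C(C)C | intermediate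
19 | 11-{(2S,3S)-2-[(tert-butyldimethylsilyl)oxy]-3-hydroxy-3,7-dimethyloct-6-en-1-yl}-2-(3-methylbut-2-en-1-yl)-3,7-bis(prop-2-en-1-yloxy)dibenzo[b,f]oxepin-10(11H)-one, both epimers at C11 (not isolated) | O=C1c2ccc(OCC=C)cc2Oc2cc(OCC=C)c(CC=C(C)C)cc2C1C[C@H](O[Si](C)(C)C(C)(C)C)[C@@](C)(O)CCC=C(C)C | intermediate
20 | target protected as the 3,7-bis(allyl ether) and as the tert-butyldimethylsilyl ether of the pyran 3-hydroxyl, (2S,3S) in the pyran ring | CC(C)=CCC[C@]1(C)OC2=C(C[C@@H]1O[Si](C)(C)C(C)(C)C)c1cc(CC=C(C)C)c(OCC=C)cc1Oc1cc(OCC=C)ccc12 | intermediate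
21 | target protected only as the tert-butyldimethylsilyl ether of the pyran 3-hydroxyl (not isolated) | CC(C)=CCC[C@]1(C)OC2=C(C[C@@H]1O[Si](C)(C)C(C)(C)C)c1cc(CC=C(C)C)c(O)cc1Oc1cc(O)ccc12 | intermediate
22 | CNP0185870.1: 2-prenyl-dibenzo[b,f]oxepine-3,7-diol with a (2S,3S)-3-hydroxy-2-methyl-2-(4-methylpent-3-en-1-yl)-3,4-dihydro-2H-pyran ring fused at C10–C11, ring oxygen on C10 | CC(C)=CCC[C@]1(C)OC2=C(C[C@@H]1O)c1cc(CC=C(C)C)c(O)cc1Oc1cc(O)ccc12 | target

Total step count: 13. Longest linear sequence: 11 steps (3 → 22 through steps 2, 3 and 5–13).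

Steps most likely to fail

Step 9. Under aprotic conditions the Payne equilibrium may be slow or lie far on the side of the trisubstituted 2,3-epoxide, so that the sulfonyl carbanion is lost by proton transfer or opens the epoxide unselectively before the terminal epoxide is trapped. Fallback: the terminal epoxide is made as a discrete compound by a thioether route. Setting out from 2, Payne rearrangement–opening in the aqueous mode with 2-methylpropane-2-thiol and NaOH in t-BuOH–H2O at reflux should give (2R,3S)-1-(tert-butylsulfanyl)-3,7-dimethyloct-6-ene-2,3-diol F1. S-Methylation with Me3OBF4 in CH2Cl2 should give the sulfonium tetrafluoroborate F2. NaH in THF should then close the secondary alkoxide onto C1 with loss of the sulfide to give epoxy alcohol 13, now isolated. Its sodium alkoxide is opened by the dianion of 12 (NaN(SiMe3)2, THF–DMPU, 0 → 40 °C), which comes back to the route at 14.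

Step 11. Addition of the hindered tertiary carbanion may be slow, so that proton exchange, attack of the tertiary alkoxide on the acyl imidazolide or an aryl migration of the Truce–Smiles type outruns ring closure. Fallback: the ring is closed before the side chain is attached.
- Setting out from 11, NaH in THF should induce Dieckmann-type condensation of the unsubstituted sulfonyl carbanion onto the methyl ester, driven by enolate formation, to give 11-(benzenesulfonyl)-2-(3-methylbut-2-en-1-yl)-3,7-bis(prop-2-en-1-yloxy)dibenzo[b,f]oxepin-10(11H)-one F3; the C10–C11 bond is still the ring-closing bond.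
- SmI2 in THF–MeOH should give the parent 2-(3-methylbut-2-en-1-yl)-3,7-bis(prop-2-en-1-yloxy)dibenzo[b,f]oxepin-10(11H)-one F4.
- 1,1-Dimethylhydrazine (AcOH cat., EtOH, reflux) should give its N,N-dimethylhydrazone F5.
- The C11 aza-enolate of F5 (LiN(iPr)2, THF, 0 °C) should open epoxide 13, generated in the flask from 2 and NaH, to give the hydrazone diol F6.
- TBSCl–imidazole should silylate the secondary hydroxyl to give the silyl ether F7.
- Aqueous oxalic acid–THF and then PPTS in toluene over molecular sieves should release the ketone and cyclodehydrate it through the tertiary alcohol, which comes back to the route at 20.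

Step 2. The acidic phenol may protodestannylate the allylic stannane, the phenoxide may inhibit the catalyst, and part of the coupling may occur at the branched (γ) terminus. Fallback: the phenol is masked with a group that tolerates zerovalent palladium and is exchanged for allyl in one operation. Setting out from 3, TBSCl–imidazole in DMF should give 5-bromo-4-[(tert-butyldimethylsilyl)oxy]-2-fluorobenzaldehyde F8. The Stille coupling under the conditions of step 2 should give 4-[(tert-butyldimethylsilyl)oxy]-2-fluoro-5-(3-methylbut-2-en-1-yl)benzaldehyde F9. CsF with allyl bromide in DMF should cleave the aryl silyl ether and alkylate the phenoxide in the same flask, which comes back to the route at 5.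

Further compounds

F1 | step 9 | (2R,3S)-1-(tert-butylsulfanyl)-3,7-dimethyloct-6-ene-2,3-diol | CC(C)(C)SC[C@H](O)[C@@](C)(O)CCC=C(C)C
F2 | step 9 | tert-butyl[(2R,3S)-2,3-dihydroxy-3,7-dimethyloct-6-en-1-yl]methylsulfonium tetrafluoroborate | C[S+](C[C@H](O)[C@@](C)(O)CCC=C(C)C)C(C)(C)C.F[B-](F)(F)F
F3 | step 11 | 11-(benzenesulfonyl)-2-(3-methylbut-2-en-1-yl)-3,7-bis(prop-2-en-1-yloxy)dibenzo[b,f]oxepin-10(11H)-one | O=C1c2ccc(OCC=C)cc2Oc2cc(OCC=C)c(CC=C(C)C)cc2C1S(=O)(=O)c1ccccc1
F4 | step 11 | 2-(3-methylbut-2-en-1-yl)-3,7-bis(prop-2-en-1-yloxy)dibenzo[b,f]oxepin-10(11H)-one | O=C1c2ccc(OCC=C)cc2Oc2cc(OCC=C)c(CC=C(C)C)cc2C1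
F5 | step 11 | N,N-dimethylhydrazone of F4 | CN(C)N=C1c2ccc(OCC=C)cc2Oc2cc(OCC=C)c(CC=C(C)C)cc2C1
F6 | step 11 | N,N-dimethylhydrazone of 11-[(2S,3S)-2,3-dihydroxy-3,7-dimethyloct-6-en-1-yl]-2-(3-methylbut-2-en-1-yl)-3,7-bis(prop-2-en-1-yloxy)dibenzo[b,f]oxepin-10(11H)-one | CN(C)N=C1c2ccc(OCC=C)cc2Oc2cc(OCC=C)c(CC=C(C)C)cc2C1C[C@H](O)[C@@](C)(O)CCC=C(C)C
F7 | step 11 | N,N-dimethylhydrazone of 19 | CN(C)N=C1c2ccc(OCC=C)cc2Oc2cc(OCC=C)c(CC=C(C)C)cc2C1C[C@H](O[Si](C)(C)C(C)(C)C)[C@@](C)(O)CCC=C(C)C
F8 | step 2 | 5-bromo-4-[(tert-butyldimethylsilyl)oxy]-2-fluorobenzaldehyde | O=Cc1cc(Br)c(O[Si](C)(C)C(C)(C)C)cc1F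
F9 | step 2 | 4-[(tert-butyldimethylsilyl)oxy]-2-fluoro-5-(3-methylbut-2-en-1-yl)benzaldehyde | O=Cc1cc(CC=C(C)C)c(O[Si](C)(C)C(C)(C)C)cc1F
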